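## Retrosynthetic overview

1. Target 25 ⇒ alkynol 24 (dihydrofuran ring closed last, O16–C15) ⇒ Δ5 alkene 18 (6β-OAc through the 5,6-epoxide, the 6-ketone and α-face hydride).
2. 18 ⇒ methyl ketal 15 by a Prins-type closure of ring B through the C9–C10 bond. The strategy rests on C9 (ether carbon, spiro atom shared by ring B and the C9–C11–C12–C13–O tetrahydrofuran) standing next to the quaternary, methyl-bearing C10 in ring B.
3. 15 ⇒ hydrazone 6 + alkynyl epoxide 11 (C11–C12 bond by azaenolate opening; hydrolysis; ketalization closes the tetrahydrofuran ring).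
4. 6 ⇒ dihydro-β-ionone 1 (TosMIC, then MeLi); 11 ⇒ 2-bromoallyl alcohol 7 + trimethylsilylacetylene 8 (Sonogashira; Sharpless epoxidation sets C13).
5. Ring order: ring A (present in 1) → tetrahydrofuran ring (step 9) → ring B (step 10) → dihydrofuran ring (step 17).

Key step: step 10

Assumption: labdane numbering (C1–C20) is used for all compounds; C8 is made racemic and carried as an epimer mixture until step 10, where it is expected to converge.

## Route

Step 1
Reactants: 1 dihydro-β-ionone; 2 tosylmethyl isocyanide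
Product: 3 rac-2-methyl-4-(2,6,6-trimethylcyclohex-1-en-1-yl)butanenitrile
Conditions: t-BuOK, DME/EtOH, 0 → 35 °C
Reagents that add atoms: none
Why: Van Leusen reductive cyanation turns the methyl ketone into the one-carbon-longer secondary nitrile (old carbonyl carbon = C8, nitrile carbon = C9, racemic) without touching the tetrasubstituted ring alkene.

Step 2
Reactants: 3 rac-2-methyl-4-(2,6,6-trimethylcyclohex-1-en-1-yl)butanenitrile
Product: 5 rac-3-methyl-5-(2,6,6-trimethylcyclohex-1-en-1-yl)pentan-2-one, via lithium ketiminate 4 (not isolated)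
Conditions: MeLi, Et2O, 0 °C → rt; then 1 M HCl, 0 °C
Reagents that add atoms: methyllithium, [Li]C; water, O
Why: Organolithium addition to a nitrile stops at the N-lithio ketimine, which is hydrolysed on acidic work-up to the methyl ketone (C9 carbonyl, C11 methyl).

Step 3
Reactants: 5 rac-3-methyl-5-(2,6,6-trimethylcyclohex-1-en-1-yl)pentan-2-one
Product: 6 N,N-dimethylhydrazone of 5
Conditions: Me2NNH2, AcOH (cat.), EtOH, reflux
Reagents that add atoms: 1,1-dimethylhydrazine, CN(C)N
Why: Acid-catalysed condensation gives the dimethylhydrazone, whose azaenolate opens epoxides far more reliably than the lithium enolate of the ketone.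

Step 4
Reactants: 7 2-bromoallyl alcohol; 8 trimethylsilylacetylene
Product: 9 2-methylidene-4-(trimethylsilyl)but-3-yn-1-ol
Conditions: Pd(PPh3)2Cl2 (cat.), CuI (cat.), Et3N, THF, rt
Reagents that add atoms: none
Why: Sonogashira coupling of a vinyl bromide with a terminal alkyne tolerates the free allylic alcohol.

Step 5
Reactants: 9 2-methylidene-4-(trimethylsilyl)but-3-yn-1-ol
Product: 10 (R)-{2-[(trimethylsilyl)ethynyl]oxiran-2-yl}methanol
Conditions: Ti(OiPr)4 (cat.), D-(−)-diisopropyl tartrate, t-BuOOH, 4 Å MS, CH2Cl2, −20 °C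
Reagents that add atoms: tert-butyl hydroperoxide, CC(C)(C)OO
Why: Sharpless asymmetric epoxidation of the 2-substituted allylic alcohol with the D-(−)-tartrate delivers oxygen to the face that gives the (R)-epoxy alcohol (alkynyl group lowest in priority), which sets C13.

Step 6
Reactants: 10 (R)-{2-[(trimethylsilyl)ethynyl]oxiran-2-yl}methanol
Product: 11 (S)-triisopropyl({2-[(trimethylsilyl)ethynyl]oxiran-2-yl}methoxy)silane
Conditions: TIPSCl, imidazole, DMF, 0 °C → rt
Reagents that add atoms: triisopropylsilyl chloride, CC(C)[Si](Cl)(C(C)C)C(C)C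
Why: Standard silylation of the primary alcohol installs a bulky group that later shields one face of the oxocarbenium ring and cannot enter ketal formation; the descriptor changes from R to S only through the priority rules.

Step 7
Reactants: 6 N,N-dimethylhydrazone of 5; 11 (S)-triisopropyl({2-[(trimethylsilyl)ethynyl]oxiran-2-yl}methoxy)silane
Product: 13 N,N-dimethylhydrazone of hydroxy ketone 14 (13R; C8 epimers), via lithium azaenolate 12 (not isolated)
Conditions: LDA, THF, −78 → 0 °C; then 11, 0 °C → rt; H2O
Reagents that add atoms: none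
Why: Hydrazone azaenolate alkylation: LDA deprotonates the less substituted α-carbon (C11 methyl) and the azaenolate opens the 2,2-disubstituted epoxide by SN2 attack at its CH2 (C12), forming C11–C12 without touching C13.

Step 8
Reactants: 13 N,N-dimethylhydrazone of hydroxy ketone 14
Product: 14 (7R)-7-hydroxy-3-methyl-1-(2,6,6-trimethylcyclohex-1-en-1-yl)-8-(triisopropylsilyloxy)-7-[(trimethylsilyl)ethynyl]octan-4-one (C3 epimers; in equilibrium with its cyclic hemiketal)
Conditions: CuCl2, THF/H2O (pH 7 phosphate buffer), rt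
Reagents that add atoms: water, O
Why: CuCl2-assisted hydrazone hydrolysis at neutral pH (copper binds the released hydrazine) leaves both silyl groups and the tertiary propargylic alcohol intact.

Step 9
Reactants: 14 γ-hydroxy ketone (octan-4-one above)
Product: 15 (5R)-2-methoxy-2-[4-(2,6,6-trimethylcyclohex-1-en-1-yl)butan-2-yl]-5-[(triisopropylsilyloxy)methyl]-5-[(trimethylsilyl)ethynyl]oxolane (C8 and C9 epimers; 13R)
Conditions: PPTS (cat.), HC(OMe)3, MeOH, rt
Reagents that add atoms: methanol, CO; trimethyl orthoformate, COC(OC)OC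
Why: Acid-catalysed ketalization closes the tertiary hydroxyl onto the C9 ketone and exchanges the hemiketal to the methyl ketal while the orthoformate removes water; the C8/C9 mixture is acceptable because both centres are reset in step 10.

Step 10
Reactants: 15 cyclic methyl ketal (oxolane above)
Product: 18 (13R)-9α,13-epoxy-16-(triisopropylsilyloxy)-15-(trimethylsilyl)labd-5-en-14-yne [8α-methyl; 10β-methyl], via oxocarbenium triflate 16 (not isolated), via C5 carbocation 17 (not isolated)
Conditions: TMSOTf (1.2 equiv), 2,6-di-tert-butyl-4-methylpyridine (1.5 equiv), CH2Cl2, −78 → 0 °C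
Reagents that add atoms: none
Why: Proposed new method: TMSOTf removes the methoxy group of 15 to give the five-membered oxocarbenium ion 16, C10 of the tetrasubstituted C5=C10 alkene attacks C9 to join two fully substituted carbons, and the tertiary C5 cation 17 loses a C6 proton to the hindered pyridine to give the Δ5 alkene; the closest known reaction types are intramolecular Prins cyclizations of cyclic oxocarbenium ions onto alkenes and acetal-initiated cation–olefin cyclizations of ionone-type cyclohexenes, neither shown for a ketal-derived spiro oxocarbenium ion forming vicinal fully substituted centres. Ring B closes in the 6-endo mode (C5 and C10 both end up in the ring) through a chair, while attack through C5 (5-exo, spiro ring, three contiguous fully substituted carbons beside the gem-dimethyl group) is disfavoured. C9 is set by attack of C10 on the oxocarbenium face anti to the C16 CH2OTIPS arm and syn to the slim alkyne of the fixed C13 centre; C10 is set relative to C9 by the chair in which the ring oxygen is axial, near the developing C5 cation, and the C11 methylene is equatorial; C8 is set by its equatorial methyl group, since an axial C17 would clash 1,3-diaxially with C20. Both C8 epimers can funnel into this chair because 16 equilibrates with its enol ethers through the pyridinium triflate formed in the flask, which can reprotonate an enol ether but not the product alkene, so the C–C bond formation is irreversible. The step therefore needs face selectivity at C9 and the oxygen-axial chair topicity at C10, secured by the C13 substituents and by the C17/C20 interaction.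

Step 11
Reactants: 18 Δ5 alkene from step 10
Product: 19 5α,6α-epoxide of 18
Conditions: mCPBA, NaHCO3, CH2Cl2, 0 °C
Reagents that add atoms: 3-chloroperoxybenzoic acid, OOC(=O)c1cccc(Cl)c1
Why: Prilezhaev epoxidation takes the electron-rich trisubstituted alkene much faster than the silyl alkyne, expected anti to the axial C19 and C20 methyl groups; the face does not matter because C5 and C6 are reset in steps 12 to 14.

Step 12
Reactants: 19 5α,6α-epoxide of 18
Product: 20 (13R)-9α,13-epoxy-16-(triisopropylsilyloxy)-15-(trimethylsilyl)-5β-labd-14-yn-6-one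
Conditions: BF3·OEt2, toluene, −78 → −20 °C
Reagents that add atoms: none
Why: Meinwald rearrangement: the Lewis acid opens the tertiary C5–O bond and the C6 hydrogen shifts to C5 anti to the leaving oxygen, expected to give the 6-ketone first as the cis-fused 5β-H isomer, as with steroidal 5,6-epoxides.

Step 13
Reactants: 20 5β-H 6-ketone
Product: 21 (13R)-9α,13-epoxy-16-(triisopropylsilyloxy)labd-14-yn-6-one (5α-H)
Conditions: NaOMe (cat.), MeOH/THF, rt
Reagents that add atoms: none
Why: Methoxide enolizes the ketone toward C5 and should equilibrate the ring fusion to the more stable trans-decalin (5α-H), and it cleaves the alkynyl C–Si bond by methanolysis; C8 is not α to the carbonyl and is untouched.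

Step 14
Reactants: 21 5α-H 6-ketone with terminal alkyne
Product: 22 (13R)-9α,13-epoxy-16-(triisopropylsilyloxy)labd-14-yn-6β-ol
Conditions: NaBH4, MeOH/THF, 0 °C → rt
Reagents that add atoms: none
Why: Hydride reduction of the cyclohexanone: the β face of C6 is screened by the axial C19 and C20 methyl groups, so hydride should arrive from the α face and give the axial 6β-alcohol.

Step 15
Reactants: 22 6β-alcohol
Product: 23 (13R)-6β-acetoxy-9α,13-epoxy-16-(triisopropylsilyloxy)labd-14-yne
Conditions: Ac2O, DMAP, Et3N, CH2Cl2, 40 °C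
Reagents that add atoms: acetic anhydride, CC(=O)OC(C)=O
Why: DMAP-catalysed acylation forces the hindered axial secondary alcohol to the acetate before the acid-sensitive enol ether is made.

Step 16
Reactants: 23 6β-acetate silyl ether
Product: 24 (13R)-6β-acetoxy-9α,13-epoxylabd-14-yn-16-ol
Conditions: TBAF, AcOH, THF, rt
Reagents that add atoms: none
Why: Fluoride cleaves the primary triisopropylsilyl ether, and the acetic acid buffer keeps the hindered acetate and the terminal alkyne intact.

Step 17
Reactants: 24 alkynol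
Product: 25 (13R)-6β-acetoxy-9α,13:15,16-diepoxylabd-14-ene (CNP0242014.1)
Conditions: Mo(CO)6 (25 mol%), Et3N, Et2O, hν (350 nm), rt
Reagents that add atoms: none
Why: Molybdenum-catalysed endo cycloisomerization of a but-3-yn-1-ol: the terminal alkyne rearranges to a vinylidene on molybdenum and the C16 hydroxyl adds to C15, closing the 2,3-dihydrofuran (5-endo) without touching C13, while triethylamine protects the enol ether.

## Compound list

1 | dihydro-β-ionone | CC(=O)CCC1=C(C)CCCC1(C)C | starting material
2 | tosylmethyl isocyanide | Cc1ccc(cc1)S(=O)(=O)C[N+]#[C-] | starting material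
3 | rac-2-methyl-4-(2,6,6-trimethylcyclohex-1-en-1-yl)butanenitrile | CC(C#N)CCC1=C(C)CCCC1(C)C | intermediate
4 | lithium ketiminate from 3 and MeLi | CC(CCC1=C(C)CCCC1(C)C)C(C)=N[Li] | intermediate (not isolated)
5 | rac-3-methyl-5-(2,6,6-trimethylcyclohex-1-en-1-yl)pentan-2-one | CC(C(C)=O)CCC1=C(C)CCCC1(C)C | intermediate
6 | N,N-dimethylhydrazone of 5 | CC(CCC1=C(C)CCCC1(C)C)C(C)=NN(C)C | intermediate
7 | 2-bromoallyl alcohol | OCC(Br)=C | starting material
8 | trimethylsilylacetylene | C#C[Si](C)(C)C | starting material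
9 | 2-methylidene-4-(trimethylsilyl)but-3-yn-1-ol | OCC(=C)C#C[Si](C)(C)C | intermediate
10 | (R)-{2-[(trimethylsilyl)ethynyl]oxiran-2-yl}methanol | C1[C@](CO)(C#C[Si](C)(C)C)O1 | intermediate
11 | (S)-triisopropyl({2-[(trimethylsilyl)ethynyl]oxiran-2-yl}methoxy)silane | C1[C@](CO[Si](C(C)C)(C(C)C)C(C)C)(C#C[Si](C)(C)C)O1 | intermediate
12 | lithium azaenolate of 6 (deprotonated at C11) | C=C(N([Li])N(C)C)C(C)CCC1=C(C)CCCC1(C)C | intermediate (not isolated)
13 | γ-hydroxy hydrazone (13R, C8 epimers) | CC(CCC1=C(C)CCCC1(C)C)C(CC[C@](O)(CO[Si](C(C)C)(C(C)C)C(C)C)C#C[Si](C)(C)C)=NN(C)C | intermediate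
14 | γ-hydroxy ketone (13R, C8 epimers) | CC(CCC1=C(C)CCCC1(C)C)C(=O)CC[C@](O)(CO[Si](C(C)C)(C(C)C)C(C)C)C#C[Si](C)(C)C | intermediate
15 | cyclic methyl ketal (13R, C8 and C9 epimers), key-step precursor | CC1=C(CCC(C)C2(OC)CC[C@](CO[Si](C(C)C)(C(C)C)C(C)C)(C#C[Si](C)(C)C)O2)C(C)(C)CCC1 | intermediate
16 | five-membered oxocarbenium triflate (C9=O+) | CC1=C(CCC(C)C2=[O+][C@@](CO[Si](C(C)C)(C(C)C)C(C)C)(C#C[Si](C)(C)C)CC2)C(C)(C)CCC1.[O-]S(=O)(=O)C(F)(F)F | intermediate (not isolated)
17 | cyclized tertiary C5 carbocation (triflate) | C1C[C@@H](C)[C@]2(CC[C@](CO[Si](C(C)C)(C(C)C)C(C)C)(C#C[Si](C)(C)C)O2)[C@@]2(C)CCCC(C)(C)[C+]12.[O-]S(=O)(=O)C(F)(F)F | intermediate (not isolated)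
18 | (13R)-9α,13-epoxy-16-(triisopropylsilyloxy)-15-(trimethylsilyl)labd-5-en-14-yne (8α-CH3, 10β-CH3), key-step product | C1C[C@@H](C)[C@]2(CC[C@](CO[Si](C(C)C)(C(C)C)C(C)C)(C#C[Si](C)(C)C)O2)[C@@]2(C)CCCC(C)(C)C=12 | intermediate
19 | 5α,6α-epoxide of 18 | O1[C@H]2C[C@@H](C)[C@]3(CC[C@](CO[Si](C(C)C)(C(C)C)C(C)C)(C#C[Si](C)(C)C)O3)[C@@]3(C)CCCC(C)(C)[C@]123 | intermediate
20 | 6-ketone, 5β-H (cis-fused), silyl alkyne | O=C1C[C@@H](C)[C@]2(CC[C@](CO[Si](C(C)C)(C(C)C)C(C)C)(C#C[Si](C)(C)C)O2)[C@@]2(C)CCCC(C)(C)[C@@H]12 | intermediate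
21 | 6-ketone, 5α-H (trans-fused), terminal alkyne | O=C1C[C@@H](C)[C@]2(CC[C@](CO[Si](C(C)C)(C(C)C)C(C)C)(C#C)O2)[C@@]2(C)CCCC(C)(C)[C@H]12 | intermediate
22 | 6β-alcohol | O[C@@H]1C[C@@H](C)[C@]2(CC[C@](CO[Si](C(C)C)(C(C)C)C(C)C)(C#C)O2)[C@@]2(C)CCCC(C)(C)[C@H]12 | intermediate
23 | 6β-acetate, 16-silyl ether | CC(=O)O[C@@H]1C[C@@H](C)[C@]2(CC[C@](CO[Si](C(C)C)(C(C)C)C(C)C)(C#C)O2)[C@@]2(C)CCCC(C)(C)[C@H]12 | intermediate
24 | 6β-acetoxy-16-hydroxy-14-yne | CC(=O)O[C@@H]1C[C@@H](C)[C@]2(CC[C@](CO)(C#C)O2)[C@@]2(C)CCCC(C)(C)[C@H]12 | intermediate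
25 | (13R)-6β-acetoxy-9α,13:15,16-diepoxylabd-14-ene (5α-H, 8α-CH3, 10β-CH3), CNP0242014.1 | CC(=O)O[C@@H]1C[C@@H](C)[C@]2(CC[C@]3(C=COC3)O2)[C@@]2(C)CCCC(C)(C)[C@H]12 | target

## Step count

Total steps: 17. Longest linear sequence: 14 (steps 1–3 and 7–17, or steps 4–17).

## Steps most likely to fail

**Step 10 (Proposed new method).** The ionized ketal may rest as its enol ethers and never cyclize. C10 may attack the wrong oxocarbenium face or through the oxygen-equatorial chair. The C5 cation may revert by retro-Prins fragmentation or shift a C4 methyl group. C8 may fail to equilibrate before cyclization.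

Fallback with known chemistry: the ring-A alkene is made an allylsilane, so the closure becomes an intramolecular Hosomi–Sakurai reaction of a ketal. It sets out from epoxide 11, partnered with commercial β-ionone (CC(=O)/C=C/C1=C(C)CCCC1(C)C), and comes back at 18. Copper-catalysed enantioselective conjugate silylation of β-ionone (PhMe2Si–Bpin, CuCl, chiral imidazolinium salt, NaOtBu, then MeOH) should give the (R)-β-silyl ketone F1. The conditions of steps 1, 2 and 3 then give the silyl nitrile F2, the silyl methyl ketone F3 and its dimethylhydrazone F4. Azaenolate opening of 11 as in step 7 gives the silyl hydroxy hydrazone F5, CuCl2 hydrolysis gives the silyl hydroxy ketone F6, and PPTS/HC(OMe)3/MeOH gives the silylated methyl ketal F7. TMSOTf (cat.) in CH2Cl2 at −78 °C then closes ring B: C10, the γ-carbon of the allylsilane, attacks C9 anti to the axial C6–Si bond, and the β-silyl C5 cation loses silicon to give 18. The C6–Si centre fixes the alkene face and C13 the oxocarbenium face, so the chair topicity no longer rests on a small conformational preference, and no proton is set free.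

**Step 12.** The C5 cation formed on Lewis-acid opening of the epoxide may break the new C9–C10 bond (Grob-type fragmentation back to an oxocarbenium ion) or shift a C4 methyl group instead of the C6 hydrogen.

Fallback: radical, reductive opening of the same epoxide. It sets out from 19 and comes back at 21. Cp2TiCl (from Cp2TiCl2 and Mn dust) with 1,4-cyclohexadiene in THF cleaves the C5–O bond homolytically; the tertiary C5 radical takes up hydrogen and gives the 6α-alcohol F8 (C5 epimers). Dess–Martin oxidation gives the 6-ketone as 20 together with its 5α-H epimer F9, and the NaOMe/MeOH treatment of step 13 converts both into 21.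

**Step 7.** SN2 opening at the epoxide CH2 next to the fully substituted C13 may be slow, and base-induced isomerization of the epoxide or attack through the alkyne (SN2′) may compete.

Fallback: the C11–C12 bond is made with an acetylide and the ketal by alkyne hydroalkoxylation. It sets out from nitrile 3 and epoxide 11 and comes back at 15. DIBAL-H reduction of 3 (toluene, −78 °C; aqueous HCl) gives the aldehyde F10, and Ohira–Bestmann homologation (K2CO3, MeOH) gives the terminal alkyne F11. Its lithium acetylide with BF3·OEt2 (THF, −78 °C) opens 11 at CH2 to give the homopropargylic alcohol F12. Ph3PAuCl/AgOTf (cat.) in MeOH adds the C13 hydroxyl to C9 of the C9≡C11 alkyne (5-endo) and methanol to the resulting enol ether, giving 15.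

## Further compounds

F1 | step 10 | (R)-4-[dimethyl(phenyl)silyl]-4-(2,6,6-trimethylcyclohex-1-en-1-yl)butan-2-one | CC(=O)C[C@@H]([Si](C)(C)c1ccccc1)C1=C(C)CCCC1(C)C
F2 | step 10 | silyl nitrile (6R, C8 epimers) | CC(C#N)C[C@@H]([Si](C)(C)c1ccccc1)C1=C(C)CCCC1(C)C
F3 | step 10 | silyl methyl ketone (6R, C8 epimers) | CC(C(C)=O)C[C@@H]([Si](C)(C)c1ccccc1)C1=C(C)CCCC1(C)C
F4 | step 10 | N,N-dimethylhydrazone of F3 | CC(C[C@@H]([Si](C)(C)c1ccccc1)C1=C(C)CCCC1(C)C)C(C)=NN(C)C
F5 | step 10 | silyl γ-hydroxy hydrazone (6R, 13R) | CC(C[C@@H]([Si](C)(C)c1ccccc1)C1=C(C)CCCC1(C)C)C(CC[C@](O)(CO[Si](C(C)C)(C(C)C)C(C)C)C#C[Si](C)(C)C)=NN(C)C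
F6 | step 10 | silyl γ-hydroxy ketone (6R, 13R) | CC(C[C@@H]([Si](C)(C)c1ccccc1)C1=C(C)CCCC1(C)C)C(=O)CC[C@](O)(CO[Si](C(C)C)(C(C)C)C(C)C)C#C[Si](C)(C)C
F7 | step 10 | C6-silylated cyclic methyl ketal (6R, 13R) | CC1=C([C@H]([Si](C)(C)c2ccccc2)CC(C)C2(OC)CC[C@](CO[Si](C(C)C)(C(C)C)C(C)C)(C#C[Si](C)(C)C)O2)C(C)(C)CCC1
F8 | step 12 | 6α-alcohol with C5–H (C5 epimers), silyl alkyne | O[C@H]1C[C@@H](C)[C@]2(CC[C@](CO[Si](C(C)C)(C(C)C)C(C)C)(C#C[Si](C)(C)C)O2)[C@@]2(C)CCCC(C)(C)C12
F9 | step 12 | 5α-H epimer of 20 | O=C1C[C@@H](C)[C@]2(CC[C@](CO[Si](C(C)C)(C(C)C)C(C)C)(C#C[Si](C)(C)C)O2)[C@@]2(C)CCCC(C)(C)[C@H]12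
F10 | step 7 | rac-2-methyl-4-(2,6,6-trimethylcyclohex-1-en-1-yl)butanal | CC(C=O)CCC1=C(C)CCCC1(C)C
F11 | step 7 | rac-3-methyl-5-(2,6,6-trimethylcyclohex-1-en-1-yl)pent-1-yne | CC(C#C)CCC1=C(C)CCCC1(C)C
F12 | step 7 | homopropargylic alcohol (13R, C8 epimers) | CC(CCC1=C(C)CCCC1(C)C)C#CC[C@](O)(CO[Si](C(C)C)(C(C)C)C(C)C)C#C[Si](C)(C)C
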